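The route rests on disconnecting ring A itself: its OMe (C3) and OH (C5) sit meta to the chain-bearing carbon C1, which is the oxygen pattern of a 5-alkylcyclohexane-1,3-dione. Ring A is therefore built late, as a saturated carbocycle, by annulating dimethyl malonate onto a methyl enone: conjugate addition at the enone β-carbon (future C1) followed by Claisen closure of the methyl ketone onto a malonate ester should form two C–C bonds and the complete six-membered ring in one operation. The precursor is an E-methyl enone that already carries the fourteen-carbon tether, its E-alkene and ring B as a bis-isopropyl ether. Enol-ether formation on the symmetric dione, then dehydrogenation, differentiates OMe from OH.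

Key step: step 7

Remark: the β-dicarbonyl compounds 16–18 are written as keto tautomers although they should exist largely as enols; the stereocentres of 15–21 are racemic and vanish on aromatisation, so the E-alkene (set in step 3, retained in step 4) is the only stereo-element of the target.

Step 1
Reactants: 1 5-bromoresorcinol (5-bromobenzene-1,3-diol)
Product: 2 1-bromo-3,5-di(propan-2-yloxy)benzene
Conditions: 2-bromopropane (3 equiv), K2CO3, DMF, 60 °C
Reagents that add atoms: 2-bromopropane, CC(C)Br
Why: Williamson ether synthesis, in which both phenoxides displace bromide from the secondary halide in a polar aprotic solvent while the aryl bromide stays inert, and excess halide covers loss by elimination.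

Step 2
Reactants: 2 1-bromo-3,5-di(propan-2-yloxy)benzene; 3 5-bromopent-1-ene
Product: 5 1-(pent-4-en-1-yl)-3,5-di(propan-2-yloxy)benzene, via pent-4-en-1-ylmagnesium bromide 4 (not isolated)
Conditions: 3, Mg, THF, 40 °C; then 2, Pd(dppf)Cl2 (3 mol %), THF, 50 °C
Reagents that add atoms: none
Why: Kumada–Corriu coupling, in which the primary alkyl Grignard reagent transmetalates to the arylpalladium bromide and the wide-bite-angle dppf ligand favours reductive elimination over β-hydride elimination, so the terminal alkene should stay in place.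

Step 3
Reactants: 6 dec-9-yn-1-ol
Product: 8 (9E)-10-iododec-9-en-1-ol, via alkenylzirconocene chloride 7 (not isolated)
Conditions: Cp2Zr(H)Cl (2.3 equiv), THF, rt; then I2 (1.1 equiv), 0 °C
Reagents that add atoms: iodine, II
Why: Hydrozirconation–iodinolysis, in which the first equivalent of Cp2Zr(H)Cl caps the hydroxyl as a zirconium alkoxide, the second adds Zr–H syn across the terminal alkyne with zirconium on the terminal carbon, and iodine cleaves the C–Zr bond with retention, fixing the E geometry of the future chain alkene.

Step 4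
Reactants: 5 1-(pent-4-en-1-yl)-3,5-di(propan-2-yloxy)benzene; 8 (9E)-10-iododec-9-en-1-ol
Product: 10 (9E)-15-[3,5-di(propan-2-yloxy)phenyl]pentadec-9-en-1-ol, via B-alkyl-9-BBN 9 (not isolated)
Conditions: 5 (1.3 equiv), 9-BBN-H (1.25 equiv), THF, 0 °C → rt; then 8, Pd(dppf)Cl2 (5 mol %), 3 M aq NaOH, THF, 60 °C
Reagents that add atoms: none
Why: B-alkyl Suzuki–Miyaura coupling, in which 9-BBN-H adds anti-Markovnikov to the terminal alkene of 5 and the hydroxide-activated alkylborane couples with the alkenyl iodide with retention of the E geometry, the free hydroxyl being tolerated in the aqueous base.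

Step 5
Reactants: 10 (9E)-15-[3,5-di(propan-2-yloxy)phenyl]pentadec-9-en-1-ol
Product: 11 (9E)-15-[3,5-di(propan-2-yloxy)phenyl]pentadec-9-enal
Conditions: Dess–Martin periodinane (1.3 equiv), CH2Cl2, 0 °C → rt
Reagents that add atoms: none
Why: Dess–Martin oxidation should stop cleanly at the aldehyde and leave the isolated alkene and the aryl ethers untouched.

Step 6
Reactants: 11 (9E)-15-[3,5-di(propan-2-yloxy)phenyl]pentadec-9-enal; 12 1-(triphenylphosphoranylidene)propan-2-one
Product: 13 (3E,12E)-18-[3,5-di(propan-2-yloxy)phenyl]octadeca-3,12-dien-2-one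
Conditions: 12 (1.5 equiv), toluene, 90 °C
Reagents that add atoms: none
Why: Wittig olefination with a ketone-stabilised ylide, which reacts reversibly up to the oxaphosphetane and should therefore give the E-enone without touching the remote alkene.

Step 7
Reactants: 13 (3E,12E)-18-[3,5-di(propan-2-yloxy)phenyl]octadeca-3,12-dien-2-one; 14 dimethyl malonate
Product: 16 methyl trans-6-{(8E)-14-[3,5-di(propan-2-yloxy)phenyl]tetradec-8-en-1-yl}-2,4-dioxocyclohexane-1-carboxylate (racemic), via Michael adduct 15 (not isolated)
Conditions: 14 (1.3 equiv), NaOMe (1.5 equiv), MeOH/THF, 65 °C; then cold 1 M HCl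
Reagents that add atoms: none
Why: Methoxide deprotonates dimethyl malonate and the soft, doubly stabilised carbanion adds 1,4 to the E-enone at C4 (its β-carbon, the future chain-bearing carbon of ring A) to give keto diester 15; proton transfer then gives the enolate at the terminal methyl group of the ketone, which attacks one malonate ester carbonyl and expels methoxide. The closest known reaction type is the malonate–enone Michael addition/Claisen (Dieckmann-type) annulation used to make 5-alkylcyclohexane-1,3-diones. The ring closes in a 6-exo-trig mode, and the alternative enolate at the internal α-CH2 could only reach an ester through a four-membered ring. The chain-bearing ring carbon is formed without a controlling element and is racemic, while the ester-bearing carbon lies between two carbonyls, epimerises freely and should settle trans to the chain under thermodynamic control; both centres are erased later. The step needs conjugate addition instead of 1,2-addition and no reaction at the C12=C13 alkene or the aryl ethers: the enone is the only electrophilic alkene, 1,2-addition of malonate is reversible, and deprotonation of the acidic cyclic β-dicarbonyl product by the stoichiometric base pulls the sequence forward. Pairing NaOMe with the methyl esters avoids ester scrambling.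

Step 8
Reactants: 16 methyl trans-6-{(8E)-14-[3,5-di(propan-2-yloxy)phenyl]tetradec-8-en-1-yl}-2,4-dioxocyclohexane-1-carboxylate
Product: 18 5-{(8E)-14-[3,5-di(propan-2-yloxy)phenyl]tetradec-8-en-1-yl}cyclohexane-1,3-dione, via dioxo acid 17 (not isolated)
Conditions: 2 M aq NaOH, MeOH/THF, 70 °C; then HCl to pH 2, 80 °C
Reagents that add atoms: none
Why: Saponification followed by decarboxylation of the β-keto acid through its six-membered cyclic transition state on acidification and warming, conditions that the aryl isopropyl ethers and the isolated alkene should tolerate.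

Step 9
Reactants: 18 5-{(8E)-14-[3,5-di(propan-2-yloxy)phenyl]tetradec-8-en-1-yl}cyclohexane-1,3-dione
Product: 19 5-{(8E)-14-[3,5-di(propan-2-yloxy)phenyl]tetradec-8-en-1-yl}-3-methoxycyclohex-2-en-1-one (racemic)
Conditions: MeOH, TsOH·H2O (5 mol %), 3 Å molecular sieves, 50 °C
Reagents that add atoms: methanol, CO
Why: Acid-catalysed enol etherification of a cyclic 1,3-dione (a vinylogous Fischer esterification), in which the two carbonyls are equivalent by symmetry so that only one vinylogous methyl ester can form, as the racemate.

Step 10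
Reactants: 19 5-{(8E)-14-[3,5-di(propan-2-yloxy)phenyl]tetradec-8-en-1-yl}-3-methoxycyclohex-2-en-1-one
Product: 23 3-{(8E)-14-[3,5-di(propan-2-yloxy)phenyl]tetradec-8-en-1-yl}-5-methoxyphenol, via α-phenylselanyl enone 20 (not isolated), via selenoxide 21 (not isolated), via cyclohexadienone 22 (not isolated)
Conditions: LiN(iPr)2 (1.1 equiv), THF, −78 °C; PhSeCl (1.05 equiv), −78 °C; then pyridine, 30% aq H2O2, 0 °C → rt
Reagents that add atoms: none
Why: Enolate selenenylation followed by selenoxide syn-elimination, in which kinetic deprotonation at C6 and attack of PhSeCl anti to the C5 chain place selenium cis to H-5, the selenoxide eliminates below room temperature to the cross-conjugated dienone, and this tautomerises to the phenol; the enolate should outcompete the chain alkene for the single equivalent of PhSeCl, and pyridine-buffered peroxide limits epoxidation.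

Step 11
Reactants: 23 3-{(8E)-14-[3,5-di(propan-2-yloxy)phenyl]tetradec-8-en-1-yl}-5-methoxyphenol
Product: 24 5-[(6E)-14-(3-hydroxy-5-methoxyphenyl)tetradec-6-en-1-yl]benzene-1,3-diol
Conditions: BCl3 (1 M in CH2Cl2, 5 equiv), CH2Cl2, −78 → 0 °C; then MeOH, H2O
Reagents that add atoms: none
Why: Lewis-acid ether cleavage, in which BCl3 coordinates the ether oxygens and the secondary isopropyl groups leave as 2-chloropropane far faster than the primary methyl group, a known isopropyl-over-methyl selectivity for aryl ethers, while the isolated alkene should be inert at low temperature.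

Compound list
1 | 5-bromoresorcinol | Oc1cc(O)cc(Br)c1 | starting material
2 | 1-bromo-3,5-di(propan-2-yloxy)benzene | CC(C)Oc1cc(Br)cc(OC(C)C)c1 | intermediate
3 | 5-bromopent-1-ene | C=CCCCBr | starting material
4 | pent-4-en-1-ylmagnesium bromide | C=CCCC[Mg]Br | intermediate (not isolated)
5 | 1-(pent-4-en-1-yl)-3,5-di(propan-2-yloxy)benzene | C=CCCCc1cc(OC(C)C)cc(OC(C)C)c1 | intermediate
6 | dec-9-yn-1-ol | C#CCCCCCCCCO | starting material
7 | (E)-alkenylzirconocene chloride Cp2Zr(Cl)–CH=CH–(CH2)8–O–Zr(Cl)Cp2, hydroxyl capped as zirconocene alkoxide | Cl[Zr](C1C=CC=C1)(C1C=CC=C1)/C=C/CCCCCCCCO[Zr](Cl)(C1C=CC=C1)C1C=CC=C1 | intermediate (not isolated)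
8 | (9E)-10-iododec-9-en-1-ol | OCCCCCCCC/C=C/I | intermediate
9 | 9-{5-[3,5-di(propan-2-yloxy)phenyl]pentyl}-9-borabicyclo[3.3.1]nonane | CC(C)Oc1cc(CCCCCB2C3CCCC2CCC3)cc(OC(C)C)c1 | intermediate (not isolated)
10 | (9E)-15-[3,5-di(propan-2-yloxy)phenyl]pentadec-9-en-1-ol | OCCCCCCCC/C=C/CCCCCc1cc(OC(C)C)cc(OC(C)C)c1 | intermediate
11 | (9E)-15-[3,5-di(propan-2-yloxy)phenyl]pentadec-9-enal | O=CCCCCCCC/C=C/CCCCCc1cc(OC(C)C)cc(OC(C)C)c1 | intermediate
12 | 1-(triphenylphosphoranylidene)propan-2-one | CC(=O)C=P(c1ccccc1)(c1ccccc1)c1ccccc1 | starting material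
13 | (3E,12E)-18-[3,5-di(propan-2-yloxy)phenyl]octadeca-3,12-dien-2-one | CC(=O)/C=C/CCCCCCC/C=C/CCCCCc1cc(OC(C)C)cc(OC(C)C)c1 | intermediate
14 | dimethyl malonate | COC(=O)CC(=O)OC | starting material
15 | dimethyl 2-{(12E)-18-[3,5-di(propan-2-yloxy)phenyl]-2-oxooctadec-12-en-4-yl}propanedioate (racemic) | COC(=O)C(C(=O)OC)C(CC(C)=O)CCCCCCC/C=C/CCCCCc1cc(OC(C)C)cc(OC(C)C)c1 | intermediate (not isolated)
16 | methyl trans-6-{(8E)-14-[3,5-di(propan-2-yloxy)phenyl]tetradec-8-en-1-yl}-2,4-dioxocyclohexane-1-carboxylate (racemic; the 1S,6R enantiomer drawn) | COC(=O)[C@@H]1C(=O)CC(=O)C[C@H]1CCCCCCC/C=C/CCCCCc1cc(OC(C)C)cc(OC(C)C)c1 | intermediate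
17 | trans-6-{(8E)-14-[3,5-di(propan-2-yloxy)phenyl]tetradec-8-en-1-yl}-2,4-dioxocyclohexane-1-carboxylic acid (racemic; one enantiomer drawn) | OC(=O)[C@@H]1C(=O)CC(=O)C[C@H]1CCCCCCC/C=C/CCCCCc1cc(OC(C)C)cc(OC(C)C)c1 | intermediate (not isolated)
18 | 5-{(8E)-14-[3,5-di(propan-2-yloxy)phenyl]tetradec-8-en-1-yl}cyclohexane-1,3-dione | O=C1CC(=O)CC(CCCCCCC/C=C/CCCCCc2cc(OC(C)C)cc(OC(C)C)c2)C1 | intermediate
19 | 5-{(8E)-14-[3,5-di(propan-2-yloxy)phenyl]tetradec-8-en-1-yl}-3-methoxycyclohex-2-en-1-one (racemic; the 5R enantiomer drawn) | COC1=CC(=O)C[C@H](CCCCCCC/C=C/CCCCCc2cc(OC(C)C)cc(OC(C)C)c2)C1 | intermediate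
20 | trans-5-{(8E)-14-[3,5-di(propan-2-yloxy)phenyl]tetradec-8-en-1-yl}-3-methoxy-6-(phenylselanyl)cyclohex-2-en-1-one (racemic; the 5R,6S enantiomer drawn) | COC1=CC(=O)[C@@H]([Se]c2ccccc2)[C@H](CCCCCCC/C=C/CCCCCc3cc(OC(C)C)cc(OC(C)C)c3)C1 | intermediate (not isolated)
21 | trans-5-{(8E)-14-[3,5-di(propan-2-yloxy)phenyl]tetradec-8-en-1-yl}-3-methoxy-6-(phenylseleninyl)cyclohex-2-en-1-one (racemic, both configurations at selenium) | COC1=CC(=O)[C@@H]([Se](=O)c2ccccc2)[C@H](CCCCCCC/C=C/CCCCCc3cc(OC(C)C)cc(OC(C)C)c3)C1 | intermediate (not isolated)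
22 | 5-{(8E)-14-[3,5-di(propan-2-yloxy)phenyl]tetradec-8-en-1-yl}-3-methoxycyclohexa-2,5-dien-1-one | COC1=CC(=O)C=C(CCCCCCC/C=C/CCCCCc2cc(OC(C)C)cc(OC(C)C)c2)C1 | intermediate (not isolated)
23 | 3-{(8E)-14-[3,5-di(propan-2-yloxy)phenyl]tetradec-8-en-1-yl}-5-methoxyphenol | COc1cc(O)cc(CCCCCCC/C=C/CCCCCc2cc(OC(C)C)cc(OC(C)C)c2)c1 | intermediate
24 | 5-[(6E)-14-(3-hydroxy-5-methoxyphenyl)tetradec-6-en-1-yl]benzene-1,3-diol | COc1cc(O)cc(CCCCCCC/C=C/CCCCCc2cc(O)cc(O)c2)c1 | target

Total step count: 11. Longest linear sequence: 10 steps (steps 1, 2 and 4–11, from 5-bromoresorcinol).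

Steps most likely to fail

Step 10. The chain alkene may compete with the enolate for the selenium electrophile, and seleninic or peroxy species may attack the alkene or the newly formed electron-rich phenol. Any selenide formed cis to the chain also lacks a syn hydrogen and would eliminate slowly. The fallback is a Saegusa–Ito dehydrogenation, which uses neither an electrophilic chalcogen nor a peroxide. It sets out from 19: LiN(iPr)2 and Me3SiCl in THF at −78 °C should give the silyl dienol ether 5-{(8E)-14-[3,5-di(propan-2-yloxy)phenyl]tetradec-8-en-1-yl}-1-methoxy-3-(trimethylsilyloxy)cyclohexa-1,3-diene F1. Pd(OAc)2 (one equivalent of divalent palladium) in MeCN at room temperature should then form the palladium enolate, and β-hydride loss from C5 gives dienone 22. Tautomerisation brings the sequence back to the route at 23.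

Step 7. The reversible Michael addition may stall before ring closure, and methoxide may deconjugate or self-condense the enone; the lipophilic substrate may also be poorly soluble in methanol. The fallback builds the same ring with the polarity of the two partners exchanged. It sets out from 11: Wittig reaction with methyl (triphenylphosphoranylidene)acetate in toluene at 80 °C should give methyl (2E,11E)-17-[3,5-di(propan-2-yloxy)phenyl]heptadeca-2,11-dienoate F2. Methyl acetoacetate and NaOMe in MeOH at reflux should then add through the acetoacetate carbon to the enoate β-carbon, giving dimethyl 2-acetyl-3-{(8E)-14-[3,5-di(propan-2-yloxy)phenyl]tetradec-8-en-1-yl}pentanedioate F3. Its methyl ketone enolate closes onto the chain ester, and acidification brings the sequence back to the route at 16.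

Step 3. The unprotected hydroxyl consumes the moisture-sensitive zirconium hydride, so hydrometalation may be incomplete, or a second addition may over-reduce the alkyne. The fallback is hydroboration followed by base-promoted iodinolysis. It sets out from 6: excess catecholborane (neat, 70 °C) should add syn and anti-Markovnikov to the alkyne, and aqueous hydrolysis gives (E)-(10-hydroxydec-1-en-1-yl)boronic acid F4. Aqueous NaOH followed by I2 in Et2O at 0 °C should replace boron by iodine with retention of the E geometry, which brings the sequence back to the route at 8.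

Further compounds
F1 | step 10 | 5-{(8E)-14-[3,5-di(propan-2-yloxy)phenyl]tetradec-8-en-1-yl}-1-methoxy-3-(trimethylsilyloxy)cyclohexa-1,3-diene (racemic; one enantiomer drawn) | COC1=CC(O[Si](C)(C)C)=C[C@H](CCCCCCC/C=C/CCCCCc2cc(OC(C)C)cc(OC(C)C)c2)C1
F2 | step 7 | methyl (2E,11E)-17-[3,5-di(propan-2-yloxy)phenyl]heptadeca-2,11-dienoate | COC(=O)/C=C/CCCCCCC/C=C/CCCCCc1cc(OC(C)C)cc(OC(C)C)c1
F3 | step 7 | dimethyl 2-acetyl-3-{(8E)-14-[3,5-di(propan-2-yloxy)phenyl]tetradec-8-en-1-yl}pentanedioate (mixture of racemic diastereomers) | COC(=O)CC(CCCCCCC/C=C/CCCCCc1cc(OC(C)C)cc(OC(C)C)c1)C(C(C)=O)C(=O)OC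
F4 | step 3 | (E)-(10-hydroxydec-1-en-1-yl)boronic acid | OCCCCCCCC/C=C/B(O)O
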